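The earlier runs and the new flask are simulated for substances that don't exist; scatter was added.

A closed flask moves reagent between its phases and into products, but what was charged stays the sum of those forms, so I counted from the flask's 0.950 equivalents, reagent charged over substrate charged, and took the even charge of one equivalent as the zero of my scale.

| flask | substrate | reagent in the second phase | remark | time | volume of the second phase over the first |
|---|---|---|---|---|---|
| maple | 0.12 M | 0.16 M | run made earlier |  |  |
| ash | 0.12 M | 0.25 M | run made earlier |  |  |
| elm | 0.18 M | 0.114 M | run made earlier |  |  |
| flask | 0.12 M | 0.114 M |  | 12 h | 0.25 |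

| run | time / h | target / % |
|---|---|---|
| maple | 1.50 | 22.4 |
| maple | 3.00 | 28.8 |
| maple | 5.00 | 27.0 |
| maple | 6.00 | 22.7 |
| maple | 8.00 | 13.4 |
| maple | 10.0 | 7.7 |
| maple | 12.0 | 5.1 |
| ash | 0.667 | 19.2 |
| ash | 2.00 | 37.3 |
| ash | 3.00 | 35.0 |
| ash | 5.00 | 15.5 |
| ash | 8.00 | 1.6 |
| ash | 10.0 | 0.6 |
| ash | 12.0 | 0.1 |
| elm | 1.00 | 7.2 |
| elm | 2.00 | 8.8 |
| elm | 3.00 | 9.4 |
| elm | 6.00 | 10.1 |
| elm | 12.0 | 9.7 |

(standard deviation of a reading: 0.3 percentage points)

- in the second phase: reagent in the second phase; everything else is in the first
- charges count per volume of the first phase; a concentration in a rate is the amount of a species over the volume of its own phase; every rate counts per litre of the first phase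
- the earlier runs hold the two phases in the same ratio of volumes as the flask asked about

- amount of target at 12 h, in percent of the substrate charged
- the change that raises the amount of target at 12 h, in percent of the substrate charged most ("none" if none brings more than 2 percentage points) (winter / midnight / none)
- amount of target at 12 h, in percent of the substrate charged, after winter

- winter: doubling the transfer coefficient of the reagent in the second phase, all else as stated
- midnight: doubling the amount of reagent in the second phase, all else as stated

1. The elm run stood below the zero at 0.633, and its target read 10.1% at 6.00 h and 9.7% at 12.0 h. The maple run at 1.33 and the ash run at 2.08 stood above it, and their target fell. The flask lay 0.452 of the way from elm to maple.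

2. Going that far between their highest readings, 10.1% and 28.8%, gave a peak near 18.6%.

3. At 12.0 h, elm read 0.960 of its highest reading and maple 0.177 of its own. The same interpolation gave 11.2% for the flask.

4. That share was the weak link. The highest readings of maple and ash, at 3.00 h and 2.00 h, had charge-times-hours in a ratio of 0.960, so hours seemed to count with the reagent charge. The flask's 12 h then matched 8.55 h in maple, where the readings gave about 11.8%. Redoing the share with this, I committed to 13.2%.

5. Midnight would take the flask to 1.90 equivalents, close to the 2.08 of ash, which read 0.1% at 12.0 h. Winter leaves the equivalents alone, so I chose winter but could put no size on it.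

The forecast gave 15% (11% to 19%), higher than my figure, and also chose winter, at 21% (14% to 29%), saying “reagent runs out and target sits on a plateau”.

The flask gave 13.8%. The best change was winter, worth 4.4 percentage points and reaching 18.3%, while midnight changed target by −14 points.

    reagent in the reaction phase ⇌ reagent in the second phase, rate k1*([reagent in the reaction phase] - [reagent in the second phase]/K1) per volume of the first phase (partition coefficient = 2.00, kL = 0.00200 min⁻¹)
    substrate + reagent in the reaction phase → target (k = 1.70 L mol⁻¹ min⁻¹)
    reagent in the reaction phase + target → over-reacted product (k = 0.330 L mol⁻¹ min⁻¹)
    substrate + target → side product (k = 0.130 L mol⁻¹ min⁻¹)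

In the flask, substrate fell from 71.5% at 1.20 h to 6.28% at 6.00 h while side product rose to 64.8%. By 12.0 h substrate, the limiting reagent, stood at 0.0945%, and target had sunk from 22.4% to 13.8% while over-reacted product rose from 6.51% to 17.8%. Of the 0.950 equivalents, the products then held 0.836, counting 1 per target, 2 per over-reacted product and 0.5 per side product, and 0.114 remained as reagent.

The neighbour charged with 0.048 M of substrate has 2.38 equivalents, more than ash's 2.08, so the scale puts it on the side where target falls. It gave 2.01% target at 12 h, with 70.2% over-reacted product and 27.8% side product.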